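How far did the charge of Z carry this flask, given that Tuesday's run had stalled?

common to all: D 18 mol%
- Tuesday's: G 0.40 M; L 0.40 M; Z 2.5 equiv; run made earlier
- flask: G 0.20 M; L 0.20 M; Z 2.50 equiv; time 15 h

Tuesday's run (percent of the G and L together charged)

| time / h | G / % | J / % |
|---|---|---|
| 0.250 | 28.9 | 31.2 |
| 0.833 | 26.1 | 34.9 |
| 1.33 | 25.6 | 35.0 |
| 2.00 | 25.7 | 34.5 |
| 3.00 | 25.9 | 34.4 |

(scatter of a reading: 0.3 percentage points)

- D is single-handed; G and L are mirror images of each other, charged as a racemate, each of them at the stated concentration
- candidate steps: Z + D + G -> D + J; Z + D + L -> D + E; G <-> L; Z -> X; 2 Z -> Q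
- no earlier run changes the charge of D; that part of a forecast is a guess

* share of the G and L together used up at 15 h
* J at 15 h, in percent of the G and L together charged
* L at 15 h, in percent of the G and L together charged
* E at 15 h, in percent of the G and L together charged

Tuesday's G and J read 60.3 % together at the last reading, more than half of the charge, so L had fed G, and I took G and L as equal. That made the conversion 48.2 %, of which J was 71.4 %. Z stood at 1.25 of the G and L together, more than they took up, and the candidate steps give D back, so I read the stall as Z gone, the remainder lost to X or Q.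

Tuesday gave 0.827 for the return, Z taken up per Z lost, divided by the mean fraction of G and L left. For that mean I replaced the curve by its midpoint, 0.759, where the logarithmic mean gives 0.733.

What did dilution do? Every charge stood at half of Tuesday's. Uptake per Z follows D times substrate, so it fell to a quarter, while loss per Z held under Z -> X and halved under 2 Z -> Q. The return was therefore 0.207 or 0.413, and Tuesday's curve did not separate them for me.

Solved with the midpoint, these gave conversions of 19.6 % and 32.2 %. I committed to their middle, 25.9 %, hence J 18.5 %, E 7.41 % and L 37.0 %.

The forecast, on the ground that “The stall means Z has died”, gave conversion 17.5 %, J 12.6 %, L 41.3 % and E 4.9 %.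

The flask gave conversion 27.6 %, J 19.9 %, L 36.2 % and E 7.62 %.

    Z + D + G → D + J (k = 2.90 M⁻² min⁻¹)
    Z + D + L → D + E (k = 1.10 M⁻² min⁻¹)
    G ⇌ L (k = 0.770 min⁻¹)
    Z → X (k = 0.0350 min⁻¹)
    2 Z → Q (k = 0.130 M⁻¹ min⁻¹)

The flask's return came to 0.328, between my 0.207 and 0.413. Scaled to the neighbour with 31 mol% of D, it became 0.565, which gives a conversion of 39.1 %; that neighbour gave 38.6 %. In the flask Z, the limiting reagent, was down to 0.187 % of its charge at 1.50 h, well before the end, and 0 % of it stood at 15.0 h. Ten times the time changed nothing: at 150 h the flask stood at conversion 27.6 %, J 19.9 %, L 36.2 % and E 7.62 %.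

(The readings are simulated for an exercise; scatter was added.)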